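**Retrosynthetic overview**

- Feature: in ring B the hydroxyl carbon C5, the two CH carbons C4 and C3 and the benzyl-bearing C2 form the chain O–C5–C4–C3–C2(CH2Ar). This is a 2-benzylfuran with its ring oxygen; C6 and C1, with their benzyl and two-carbon substituents, are the two carbons of an alkyne.
- Ring B is the only ring built (rings A, C and D are bought as arenes). It is closed by (4+2) addition of furan 15 to ynone 12, forming C5–C6 and C1–C2, and the oxygen bridge then opens to phenol 17.
- Ynone 12 comes from the lithium acetylide of propyne 9 and morpholine amide 6. Amide 6 comes from α-arylation of 4-acetylmorpholine with aryl bromide 2. Propyne 9 and furan 15 both come from benzyl chloride 7.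
- After the key step the activating carbonyl is removed without a benzylic cation: O-benzylation, enol triflate, Pd/formate reduction to stilbene 21, then one hydrogenation that saturates the C=C bond and frees the four phenols.

Key step: step 6

Remark on the chemistry: the target has no stereocentre; 11 and 16 are racemic transients whose stereocentres vanish. Ring B is numbered C1 (CH2CH2 bridge), C2 and C6 (benzyl groups), C3 and C4 (CH), C5 (OH). Ring A is the methoxy-bearing ring, ring C the benzyl ring on C2, ring D the benzyl ring on C6.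

**Route**

Step 1
Reactants: 1 3-bromo-5-methoxyphenol
Product: 2 1-(benzyloxy)-3-bromo-5-methoxybenzene
Conditions: BnBr, K2CO3, acetone, reflux
Reagents that add atoms: benzyl bromide, BrCc1ccccc1
Why: Williamson ether synthesis, in which the phenoxide displaces bromide from the benzylic halide by SN2 and the aryl bromide and methyl ether are inert.

Step 2
Reactants: 2 1-(benzyloxy)-3-bromo-5-methoxybenzene; 3 4-acetylmorpholine
Product: 6 2-[3-(benzyloxy)-5-methoxyphenyl]-1-(morpholin-4-yl)ethan-1-one, via lithium amide enolate 4 (not isolated), via chlorozinc amide enolate 5 (not isolated)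
Conditions: 3, s-BuLi, THF, −78 °C; ZnCl2, −78 °C → rt; then 2, Pd(dba)2 (cat.), 1,2,3,4,5-pentaphenyl-1'-(di-tert-butylphosphino)ferrocene (cat.), THF, rt
Reagents that add atoms: none
Why: Palladium-catalysed α-arylation of an amide zinc enolate (a Negishi-type coupling of a Reformatsky-like reagent), whose low basicity should stop the reaction at mono-arylation and tolerate both aryl ethers.

Step 3
Reactants: 7 4-(benzyloxy)benzyl chloride; 8 ethynylmagnesium bromide
Product: 9 1-(benzyloxy)-4-(prop-2-yn-1-yl)benzene
Conditions: HC≡CMgBr (excess), CuCl (cat.), THF, 50 °C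
Reagents that add atoms: none
Why: Copper-catalysed cross-coupling of an alkynyl Grignard reagent with an activated benzylic chloride, with excess acetylide to suppress double alkylation.

Step 4
Reactants: 9 1-(benzyloxy)-4-(prop-2-yn-1-yl)benzene; 6 2-[3-(benzyloxy)-5-methoxyphenyl]-1-(morpholin-4-yl)ethan-1-one
Product: 12 1-[3-(benzyloxy)-5-methoxyphenyl]-5-[4-(benzyloxy)phenyl]pent-3-yn-2-one, via lithium acetylide 10 (not isolated), via tetrahedral lithium alkoxide 11 (not isolated)
Conditions: 9, n-BuLi, THF, −78 °C; then 6, −78 → −30 °C; inverse quench into cold 1 M HCl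
Reagents that add atoms: none
Why: Acylation of a lithium acetylide by a morpholine amide (Weinreb-type ketone synthesis), in which the tetrahedral alkoxide persists at low temperature so no second addition occurs, and the cold acidic inverse quench protonates morpholine as it is released so that it cannot add to the ynone or isomerise it.

Step 5
Reactants: 13 furan; 7 4-(benzyloxy)benzyl chloride
Product: 15 2-[4-(benzyloxy)benzyl]furan, via 2-furyllithium 14 (not isolated)
Conditions: 13 (excess), n-BuLi, THF, 0 °C; then 7, −78 °C → rt
Reagents that add atoms: none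
Why: α-Lithiation of furan followed by SN2 alkylation of the heteroaryllithium with an activated (4-alkoxy) benzylic chloride.

Step 6
Reactants: 15 2-[4-(benzyloxy)benzyl]furan; 12 1-[3-(benzyloxy)-5-methoxyphenyl]-5-[4-(benzyloxy)phenyl]pent-3-yn-2-one
Product: 17 1-{2,6-bis[4-(benzyloxy)benzyl]-3-hydroxyphenyl}-2-[3-(benzyloxy)-5-methoxyphenyl]ethan-1-one, via oxanorbornadiene cycloadduct 16 (not isolated)
Conditions: ZnI2 (1.5 equiv), 15 (1.5 equiv), CH2Cl2, 0 °C → rt
Reagents that add atoms: none
Why: ZnI2 binds the ynone carbonyl and the furan adds as the diene in an asynchronous, polar (4+2) cycloaddition: the unsubstituted α-carbon of 15 (largest HOMO coefficient) bonds to the β-alkyne carbon C4 of 12 and the benzyl-bearing α-carbon bonds to the acyl-bearing C3, which closes the six-membered carbocycle of ring B intermolecularly through the bonds that become C5–C6 and C1–C2 and gives the 7-oxanorbornadiene 16. The same Lewis acid then ionises the C–O bond at the tertiary, benzyl-bearing bridgehead, where the cation is allylic and the acyl group sits on the central carbon of the allyl system, and loss of the proton from the oxygen-bearing bridgehead carbon aromatises the ring, so that the furan oxygen becomes the C5 hydroxyl next to the ring D benzyl group. The closest known reaction type is the Lewis-acid-promoted Diels–Alder reaction of 2-alkylfurans with acetylenic ketones and esters with in situ isomerisation of the oxanorbornadiene to a phenol. The two bridgehead stereocentres of racemic 16 are destroyed on aromatisation, so no stereocentre has to be controlled. The step needs one orientation of addition and one direction of bridge opening; the first is secured by the polarisation of the partners (nucleophilic furan C5 to electrophilic ynone β-carbon) and the second by the tertiary versus secondary bridgehead. ZnI2 is chosen as a mild, oxophilic acid that leaves aryl benzyl ethers intact, because stronger or carbophilic acids would favour proton loss from the first-formed zwitterion (Friedel–Crafts alkenylation of the furan) or 6-endo hydroarylation of the alkyne by ring A.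

Step 7
Reactants: 17 1-{2,6-bis[4-(benzyloxy)benzyl]-3-hydroxyphenyl}-2-[3-(benzyloxy)-5-methoxyphenyl]ethan-1-one
Product: 18 1-{3-(benzyloxy)-2,6-bis[4-(benzyloxy)benzyl]phenyl}-2-[3-(benzyloxy)-5-methoxyphenyl]ethan-1-one
Conditions: BnBr, K2CO3, acetone, reflux
Reagents that add atoms: benzyl bromide, BrCc1ccccc1
Why: Williamson etherification of the phenol under carbonate, which does not alkylate the ketone α-carbon, so that the next step sulfonylates only the enolate oxygen and all four phenols are later released together.

Step 8
Reactants: 18 1-{3-(benzyloxy)-2,6-bis[4-(benzyloxy)benzyl]phenyl}-2-[3-(benzyloxy)-5-methoxyphenyl]ethan-1-one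
Product: 20 (Z)-1-{3-(benzyloxy)-2,6-bis[4-(benzyloxy)benzyl]phenyl}-2-[3-(benzyloxy)-5-methoxyphenyl]ethenyl trifluoromethanesulfonate, via potassium enolate 19 (not isolated)
Conditions: KN(SiMe3)2, THF, −78 °C; then PhNTf2, −78 → 0 °C
Reagents that add atoms: N-phenylbis(trifluoromethanesulfonimide), O=S(=O)(N(c1ccccc1)S(=O)(=O)C(F)(F)F)C(F)(F)F
Why: Enolate O-sulfonylation (enol triflate formation): the hindered ketone has a single, benzylic enolisable position, the enolate should place ring A trans to the bulky 2,6-disubstituted ring B (Z expected), and the double-bond geometry is of no consequence because it is erased in step 10.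

Step 9
Reactants: 20 (Z)-1-{3-(benzyloxy)-2,6-bis[4-(benzyloxy)benzyl]phenyl}-2-[3-(benzyloxy)-5-methoxyphenyl]ethenyl trifluoromethanesulfonate
Product: 21 (E)-1-(benzyloxy)-3-(2-{3-(benzyloxy)-2,6-bis[4-(benzyloxy)benzyl]phenyl}ethenyl)-5-methoxybenzene
Conditions: Pd(OAc)2 (cat.), PPh3, HCO2H, Et3N, DMF, 60 °C
Reagents that add atoms: none
Why: Palladium-catalysed formate reduction of a vinyl triflate (oxidative addition, formate exchange, decarboxylation, C–H reductive elimination with retention), which removes the oxygen without a cation at the carbon on ring B and so avoids six-membered Friedel–Crafts closure onto the flanking benzyl rings (a 9,10-dihydroanthracene) that an acid-mediated deoxygenation would risk.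

Step 10
Reactants: 21 (E)-1-(benzyloxy)-3-(2-{3-(benzyloxy)-2,6-bis[4-(benzyloxy)benzyl]phenyl}ethenyl)-5-methoxybenzene
Product: 22 3-{2-[3-hydroxy-2,6-bis(4-hydroxybenzyl)phenyl]ethyl}-5-methoxyphenol (target)
Conditions: H2 (1–3 bar), 10% Pd/C, EtOAc–MeOH, rt
Reagents that add atoms: none
Why: Heterogeneous catalytic hydrogenation should saturate the stilbene double bond and hydrogenolyse all four aryl benzyl ethers in one operation, while the aryl methyl ether and the diarylmethane C–C bonds are inert.

**Compound list**

1 | 3-bromo-5-methoxyphenol | COc1cc(O)cc(Br)c1 | starting material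
2 | 1-(benzyloxy)-3-bromo-5-methoxybenzene | COc1cc(Br)cc(OCc2ccccc2)c1 | intermediate
3 | 4-acetylmorpholine | CC(=O)N1CCOCC1 | starting material
4 | lithium enolate of 4-acetylmorpholine | C=C(O[Li])N1CCOCC1 | intermediate
5 | chlorozinc enolate of 4-acetylmorpholine (carbon-bound form) | Cl[Zn]CC(=O)N1CCOCC1 | intermediate
6 | 2-[3-(benzyloxy)-5-methoxyphenyl]-1-(morpholin-4-yl)ethan-1-one | COc1cc(CC(=O)N2CCOCC2)cc(OCc2ccccc2)c1 | intermediate
7 | 4-(benzyloxy)benzyl chloride | ClCc1ccc(OCc2ccccc2)cc1 | starting material
8 | ethynylmagnesium bromide | C#C[Mg]Br | starting material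
9 | 1-(benzyloxy)-4-(prop-2-yn-1-yl)benzene | C#CCc1ccc(OCc2ccccc2)cc1 | intermediate
10 | lithium acetylide of 9 | [Li]C#CCc1ccc(OCc2ccccc2)cc1 | intermediate
11 | lithium alkoxide of the morpholine hemiaminal (tetrahedral adduct, racemic) | COc1cc(CC(O[Li])(C#CCc2ccc(OCc3ccccc3)cc2)N2CCOCC2)cc(OCc2ccccc2)c1 | intermediate
12 | 1-[3-(benzyloxy)-5-methoxyphenyl]-5-[4-(benzyloxy)phenyl]pent-3-yn-2-one | COc1cc(OCc2ccccc2)cc(CC(=O)C#CCc2ccc(OCc3ccccc3)cc2)c1 | intermediate
13 | furan | c1ccoc1 | starting material
14 | 2-furyllithium | [Li]c1ccco1 | intermediate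
15 | 2-[4-(benzyloxy)benzyl]furan | C(c1ccco1)c1ccc(OCc2ccccc2)cc1 | intermediate
16 | 1-{1,3-bis[4-(benzyloxy)benzyl]-7-oxabicyclo[2.2.1]hepta-2,5-dien-2-yl}-2-[3-(benzyloxy)-5-methoxyphenyl]ethan-1-one (racemic; relative configuration fixed by the bridge) | COc1cc(CC(=O)C2=C(Cc3ccc(OCc4ccccc4)cc3)C3C=CC2(Cc2ccc(OCc4ccccc4)cc2)O3)cc(OCc2ccccc2)c1 | intermediate
17 | 1-{2,6-bis[4-(benzyloxy)benzyl]-3-hydroxyphenyl}-2-[3-(benzyloxy)-5-methoxyphenyl]ethan-1-one | Oc1ccc(Cc2ccc(OCc3ccccc3)cc2)c(C(=O)Cc2cc(OC)cc(OCc3ccccc3)c2)c1Cc1ccc(OCc2ccccc2)cc1 | intermediate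
18 | 1-{3-(benzyloxy)-2,6-bis[4-(benzyloxy)benzyl]phenyl}-2-[3-(benzyloxy)-5-methoxyphenyl]ethan-1-one | O=C(Cc1cc(OC)cc(OCc2ccccc2)c1)c1c(Cc2ccc(OCc3ccccc3)cc2)ccc(OCc2ccccc2)c1Cc1ccc(OCc2ccccc2)cc1 | intermediate
19 | potassium (Z)-enolate of 18 | [K]O/C(=C\c1cc(OC)cc(OCc2ccccc2)c1)c1c(Cc2ccc(OCc3ccccc3)cc2)ccc(OCc2ccccc2)c1Cc1ccc(OCc2ccccc2)cc1 | intermediate
20 | (Z)-1-{3-(benzyloxy)-2,6-bis[4-(benzyloxy)benzyl]phenyl}-2-[3-(benzyloxy)-5-methoxyphenyl]ethenyl trifluoromethanesulfonate | FC(F)(F)S(=O)(=O)O/C(=C\c1cc(OC)cc(OCc2ccccc2)c1)c1c(Cc2ccc(OCc3ccccc3)cc2)ccc(OCc2ccccc2)c1Cc1ccc(OCc2ccccc2)cc1 | intermediate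
21 | (E)-1-(benzyloxy)-3-(2-{3-(benzyloxy)-2,6-bis[4-(benzyloxy)benzyl]phenyl}ethenyl)-5-methoxybenzene | COc1cc(/C=C/c2c(Cc3ccc(OCc4ccccc4)cc3)ccc(OCc3ccccc3)c2Cc2ccc(OCc3ccccc3)cc2)cc(OCc2ccccc2)c1 | intermediate
22 | 3-{2-[3-hydroxy-2,6-bis(4-hydroxybenzyl)phenyl]ethyl}-5-methoxyphenol | COc1cc(O)cc(CCc2c(Cc3ccc(O)cc3)ccc(O)c2Cc2ccc(O)cc2)c1 | target

**Step count and risks**

Total step count: 10. Longest linear sequence: 8 steps (steps 1, 2, 4, 6, 7, 8, 9, 10).

Steps most likely to fail:

1. Step 6. The internal alkyne may add slowly, and the zwitterion formed by the first C–C bond may lose a proton before ring closure (conjugate Friedel–Crafts alkenylation of the furan). The Lewis acid may also isomerise or cyclise the ynone before the furan adds. Fallback: set out from 12 and 15 and separate the two events. Uncatalysed cycloaddition under high pressure (about 12–15 kbar, CH2Cl2, room temperature), where no Lewis acid is present to divert the addition, should give the oxanorbornadiene 16 as an isolated compound. Brief treatment of 16 with BF3·OEt2 in CH2Cl2 at −78 °C should then open the bridge at the tertiary bridgehead, and the route is rejoined at 17. This fallback makes no compound outside the list (F0).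

2. Step 4. The acetylide may deprotonate the acidic ArCH2C(=O) position instead of adding, the tetrahedral intermediate may collapse early so that free morpholine adds to the ynone, and base may isomerise the benzylic propargyl unit to an allene. Fallback: set out from 6 and 9 and replace acylation by addition to an aldehyde followed by oxidation. Partial reduction of amide 6 with Cp2Zr(H)Cl in THF should give 2-[3-(benzyloxy)-5-methoxyphenyl]acetaldehyde F1. Addition of lithium acetylide 10 (from 9 and n-BuLi, THF, −78 °C, with CeCl3 if enolisation interferes) should give racemic 1-[3-(benzyloxy)-5-methoxyphenyl]-5-[4-(benzyloxy)phenyl]pent-3-yn-2-ol F2. Oxidation with Dess–Martin periodinane buffered with NaHCO3 in CH2Cl2 should return the route to 12.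

3. Step 3. The acetylene Grignard reagent may be alkylated at both ends, and the basic acetylide may isomerise the product to the arylallene. Fallback: set out from 7 and use a capped, monofunctional alkyne. Coupling of 7 with Me3SiC≡CMgBr (CuBr cat., THF, 50 °C) should give {3-[4-(benzyloxy)phenyl]prop-1-yn-1-yl}trimethylsilane F3. Short protodesilylation (K2CO3, MeOH, 0 °C) should return the route to 9.

**Further compounds**

F0 | step 6 | none | none
F1 | step 4 | 2-[3-(benzyloxy)-5-methoxyphenyl]acetaldehyde | COc1cc(CC=O)cc(OCc2ccccc2)c1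
F2 | step 4 | 1-[3-(benzyloxy)-5-methoxyphenyl]-5-[4-(benzyloxy)phenyl]pent-3-yn-2-ol (racemic) | COc1cc(CC(O)C#CCc2ccc(OCc3ccccc3)cc2)cc(OCc2ccccc2)c1
F3 | step 3 | {3-[4-(benzyloxy)phenyl]prop-1-yn-1-yl}trimethylsilane | C[Si](C)(C)C#CCc1ccc(OCc2ccccc2)cc1
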